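**Plan**

Ring numbering: C1 (vanillate carbinol), C2, C3=C4(CH3) (E), C5, C6, C7, C8(CH3)2, C9 (acetate carbinol), C10=C11(CH3) (Z), back to C1.
Cuts, in retrosynthetic order: the two ester C–O bonds (vanilloyl at O1, acetyl at O9); the ring bond C5–C6 (allylic bromide + sulfonyl carbanion); the C10=C11 double bond (metathesis); then C3=C4 (cross-metathesis), C1–C2 (allylation), C9–C10 (vinyl addition) and C7–C8 (conjugate addition).
Enabling feature: O–C9–C10=C11–C1–O is a Z-2-ene-1,4-diol, so an iPr2Si bridge between the two oxygens gives a seven-membered 1,3-dioxa-2-silacyclohept-5-ene whose closure by metathesis can only deliver the cis alkene.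
Forward: a C6–C10 half and a C11–C5 half are made separately, tied through silicon, joined at C10=C11 inside the seven-membered ring (the only ring formed there) and untied; the eleven-membered carbocycle is then closed at C5–C6, the sulfone removed and the two esters put on.
Stereochemistry: C9 (R) from catalyst-controlled vinylzinc addition, C1 (S) from reagent-controlled allylboration, C3=C4 (E) from thermodynamically controlled cross-metathesis, C10=C11 (Z) from the ring constraint of the silicon tether.

Key step: step 6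

Remark: the ring numbering above is used for all macrocycles; 19 forms as both C6 epimers, and step 12 removes that centre.

**Route**

Step 1
Reactants: 1 isobutyraldehyde; 2 pyrrolidine; 3 phenyl vinyl sulfone
Product: 6 2,2-dimethyl-4-(phenylsulfonyl)butanal, via isobutenylpyrrolidine enamine 4 (not isolated), via aminocyclobutyl sulfone 5 (not isolated)
Conditions: 1 (1.3 equiv), 2, 4 Å MS, MeCN, rt; 3, 80 °C; then AcOH/NaOAc/H2O, 60 °C
Reagents that add atoms: water, O
Why: Stork enamine Michael addition, in which the isobutyraldehyde enamine adds to the vinyl sulfone (formal [2+2] adduct 5) and aqueous acid opens and hydrolyses the adduct to the aldehyde, whose quaternary α-carbon (C8) excludes over-alkylation and aldol condensation.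

Step 2
Reactants: 6 2,2-dimethyl-4-(phenylsulfonyl)butanal
Product: 7 (3R)-4,4-dimethyl-6-(phenylsulfonyl)hex-1-en-3-ol
Conditions: (CH2=CH)2Zn (1.5 equiv, salt-free stock solution), (+)-MIB (10 mol%), toluene, −30 → 0 °C; then 1 M HCl
Reagents that add atoms: divinylzinc, C=C[Zn]C=C
Why: Amino-alcohol-catalysed asymmetric alkenylzinc addition to an α-branched aldehyde; (−)-MIB (3-exo-morpholinoisoborneol) sends the zinc-bound group to the Si face, so its enantiomer should deliver vinyl to the Re face and set C9 as R, the sulfone being inert to organozinc reagents.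

Step 3
Reactants: 8 methacrolein
Product: 9 (3S)-2-methylhexa-1,5-dien-3-ol
Conditions: Ipc2B(CH2CH=CH2) from (+)-α-pinene (1.1 equiv), Et2O, −78 °C; then NaOH, H2O2, 0 °C → rt
Reagents that add atoms: B-allyldiisopinocampheylborane, C=CCB([C@@H]1C[C@@H]2C[C@H]([C@H]1C)C2(C)C)[C@@H]1C[C@@H]2C[C@H]([C@H]1C)C2(C)C
Why: Brown allylboration through a closed chair transition state; the (+)-α-pinene-derived Ipc2B unit directs allyl to the Si face of the enal carbonyl (1,2-addition only), which sets C1 as S.

Step 4
Reactants: 9 (3S)-2-methylhexa-1,5-dien-3-ol; 10 ethyl methacrylate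
Product: 11 ethyl (2E,5S)-5-hydroxy-2,6-dimethylhepta-2,6-dienoate
Conditions: 10 (8 equiv), (H2IMes)Cl2Ru=CH(C6H4-2-OiPr) (3 mol%), 1,4-benzoquinone (10 mol%), CH2Cl2, 40 °C
Reagents that add atoms: none
Why: Olefin cross-metathesis of a terminal alkene with a methacrylate, E-selective under thermodynamic control; the 1,1-disubstituted isopropenyl group beside the carbinol is too hindered to engage and excess methacrylate suppresses homodimerisation.

Step 5
Reactants: 7 (3R)-4,4-dimethyl-6-(phenylsulfonyl)hex-1-en-3-ol; 11 ethyl (2E,5S)-5-hydroxy-2,6-dimethylhepta-2,6-dienoate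
Product: 13 ethyl (2E,5S)-5-{[(3R)-4,4-dimethyl-6-(phenylsulfonyl)hex-1-en-3-yl]oxy(diisopropyl)silyloxy}-2,6-dimethylhepta-2,6-dienoate, via chlorosilyl ether 12 (not isolated)
Conditions: 7, iPr2SiCl2 (3 equiv), imidazole, DMAP (cat.), CH2Cl2, 0 °C → rt; excess silane off in vacuo; then 11, imidazole, DMF, rt
Reagents that add atoms: dichlorodiisopropylsilane, CC(C)[Si](Cl)(Cl)C(C)C
Why: Stepwise silylation of two alcohols with a dialkyldichlorosilane; the hindered neopentylic alcohol 7 takes up one Si–Cl of the excess reagent and the less hindered alcohol 11 then captures chlorosilane 12, which avoids symmetrical silaketals and turns residual minor enantiomers into a separable diastereomer.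

Step 6
Reactants: 13 mixed diisopropylsilylene bis-ether
Product: 14 ethyl (2E)-4-[(4S,7R)-2,2-diisopropyl-5-methyl-7-[2-methyl-4-(phenylsulfonyl)butan-2-yl]-4,7-dihydro-1,3,2-dioxasilepin-4-yl]-2-methylbut-2-enoate
Conditions: second-generation Grubbs catalyst (H2IMes)(PCy3)Cl2Ru=CHPh (10 mol%, two portions), toluene (0.005 M), 80 °C, argon sparge
Reagents that add atoms: none
Why: Temporary silicon-tethered ring-closing olefin metathesis (Chauvin mechanism): the ruthenium alkylidene loads on the monosubstituted C10 vinyl group, adds across the 1,1-disubstituted C11 alkene to a ruthenacyclobutane and releases the trisubstituted C10=C11 alkene, with ethylene as the by-product. The only ring closed is the seven-membered 1,3-dioxa-2-silacyclohept-5-ene (O–C9–C10=C11–C1–O–Si), formed by intramolecular [2+2] cycloaddition and cycloreversion at ruthenium. No stereocentre is created; C9 (R) and C1 (S) are carried in unchanged from 7 and 11, so the 1,4-relationship is fixed by the choice of enantiomers. The geometry needed (C9 and C1 cis, Z after the tether is removed) is enforced because a seven-membered ring cannot hold a trans double bond. Chemoselectivity is secured by the substrate: the ester-conjugated, trisubstituted C3=C4 alkene is electron-poor and hindered and should stay out, while high dilution and removal of ethylene disfavour dimerisation through the vinyl group.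

Step 7
Reactants: 14 seven-membered silylene acetal
Product: 15 ethyl (2E,5S,6Z,8R)-5,8-dihydroxy-2,6,9,9-tetramethyl-11-(phenylsulfonyl)undeca-2,6-dienoate
Conditions: HF·pyridine, pyridine, THF, 0 °C → rt
Reagents that add atoms: none
Why: Fluoride cleavage of a dialkoxysilane, driven by Si–F bond formation; the buffered reagent should leave the enoate, the sulfone and both allylic carbinols untouched and frees the Z-2-ene-1,4-diol.

Step 8
Reactants: 15 diol ester
Product: 16 ethyl (2E,5S,6Z,8R)-5,8-bis(tert-butyldimethylsilyloxy)-2,6,9,9-tetramethyl-11-(phenylsulfonyl)undeca-2,6-dienoate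
Conditions: TBSOTf (3 equiv), 2,6-lutidine, CH2Cl2, −78 → 0 °C
Reagents that add atoms: tert-butyldimethylsilyl triflate, CC(C)(C)[Si](C)(C)OS(=O)(=O)C(F)(F)F
Why: Silyl triflate silylation is forceful enough for the neopentylic C9 hydroxyl and non-basic towards enoate and sulfone; both oxygens must be masked against the strong base of step 11.

Step 9
Reactants: 16 bis-silyl ether ester
Product: 17 (2E,5S,6Z,8R)-5,8-bis(tert-butyldimethylsilyloxy)-2,6,9,9-tetramethyl-11-(phenylsulfonyl)undeca-2,6-dien-1-ol
Conditions: iBu2AlH (2.5 equiv), CH2Cl2, −78 °C; aq. KNaC4H4O6 (potassium sodium tartrate)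
Reagents that add atoms: none
Why: 1,2-Reduction of an α,β-unsaturated ester with a dialkylaluminium hydride at low temperature gives the E-allylic alcohol without touching the sulfone or the silyl ethers.

Step 10
Reactants: 17 allylic alcohol
Product: 18 (2E,5S,6Z,8R)-1-bromo-5,8-bis(tert-butyldimethylsilyloxy)-2,6,9,9-tetramethyl-11-(phenylsulfonyl)undeca-2,6-diene
Conditions: CBr4, PPh3, 2,6-lutidine (cat.), CH2Cl2, 0 °C
Reagents that add atoms: carbon tetrabromide, BrC(Br)(Br)Br
Why: Appel bromination of a primary allylic alcohol proceeds by SN2 at C5 under neutral conditions, so the E geometry and the silyl ethers are kept.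

Step 11
Reactants: 18 allylic bromide sulfone
Product: 19 (1S,3E,9R,10Z)-1,9-bis(tert-butyldimethylsilyloxy)-4,8,8,11-tetramethyl-6-(phenylsulfonyl)cycloundeca-3,10-diene (C6 epimers)
Conditions: 18 added over 8 h to LiN(iPr)2 (1.5 equiv), THF, −20 °C, final 0.002 M
Reagents that add atoms: none
Why: Intramolecular alkylation of an α-sulfonyl carbanion by a primary allylic bromide (SN2 at C5) under high dilution forms the C5–C6 bond and the eleven-membered ring, the Z C10=C11 alkene and the gem-dimethyl group pre-folding the chain.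

Step 12
Reactants: 19 macrocyclic sulfone
Product: 20 (1S,3E,9R,10Z)-1,9-bis(tert-butyldimethylsilyloxy)-4,8,8,11-tetramethylcycloundeca-3,10-diene
Conditions: Na/Hg (6% Na), Na2HPO4, MeOH/THF, −20 °C
Reagents that add atoms: none
Why: Reductive desulfonylation by electron transfer cleaves the C6–S bond and methanol protonates C6; the sulfone is homoallylic, so no alkene should migrate, and the allylic silyl ethers are stable.

Step 13
Reactants: 20 bis-silyl ether macrocycle
Product: 21 (1S,3E,9R,10Z)-4,8,8,11-tetramethylcycloundeca-3,10-diene-1,9-diol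
Conditions: TBAF (4 equiv), THF, rt → 45 °C
Reagents that add atoms: none
Why: Fluoride desilylation; nothing base-sensitive is left in 20, so warm fluoride can also remove the hindered C9 silyl ether while avoiding acid, which could trigger transannular reactions of the diene.

Step 14
Reactants: 22 vanillic acid
Product: 24 4-(tert-butyldimethylsilyloxy)-3-methoxybenzoic acid, via bis-silylated vanillate 23 (not isolated)
Conditions: TBSCl (2.5 equiv), imidazole, DMF, rt; then AcOH/THF/H2O (3:1:1), rt
Reagents that add atoms: tert-butyldimethylsilyl chloride, CC(C)(C)[Si](C)(C)Cl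
Why: Silylation of phenol and acid followed by selective hydrolysis of the labile silyl ester gives the phenol-protected acid.

Step 15
Reactants: 21 macrocyclic diol; 24 4-(tert-butyldimethylsilyloxy)-3-methoxybenzoic acid
Product: 25 (1S,3E,9R,10Z)-9-hydroxy-4,8,8,11-tetramethylcycloundeca-3,10-dien-1-yl 4-(tert-butyldimethylsilyloxy)-3-methoxybenzoate
Conditions: 24 (1.05 equiv), EDC·HCl (1.3 equiv), DMAP (0.2 equiv), CH2Cl2, −10 °C → rt
Reagents that add atoms: none
Why: Steglich esterification; the acylpyridinium from 24 should acylate the C1 hydroxyl (flanked by a CH2) much faster than the neopentylic C9 hydroxyl beside the quaternary C8, so one equivalent of acid should give the C1 mono-ester.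

Step 16
Reactants: 25 C1 mono-ester
Product: 26 (1S,3E,9R,10Z)-9-acetoxy-4,8,8,11-tetramethylcycloundeca-3,10-dien-1-yl 4-(tert-butyldimethylsilyloxy)-3-methoxybenzoate
Conditions: Ac2O (5 equiv), DMAP (0.5 equiv), Et3N, CH2Cl2, rt
Reagents that add atoms: acetic anhydride, CC(=O)OC(C)=O
Why: DMAP-catalysed acetylation of the remaining hindered secondary alcohol; the aryl silyl ether keeps the phenol from being acetylated.

Step 17
Reactants: 26 silyl-protected acetate
Product: 27 (1S,3E,9R,10Z)-9-acetoxy-4,8,8,11-tetramethylcycloundeca-3,10-dien-1-yl 4-hydroxy-3-methoxybenzoate (target)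
Conditions: TBAF/AcOH (1:1, 1.2 equiv), THF, 0 °C
Reagents that add atoms: none
Why: Fluoride cleavage of an aryl silyl ether is fast at 0 °C and, buffered with acetic acid, should spare both esters and prevent acyl migration.

**Compound list**

1 | isobutyraldehyde | CC(C)C=O | starting material
2 | pyrrolidine | C1CCNC1 | starting material
3 | phenyl vinyl sulfone | C=CS(=O)(=O)c1ccccc1 | starting material
4 | 1-(2-methylprop-1-en-1-yl)pyrrolidine (formed in the flask) | CC(C)=CN1CCCC1 | intermediate
5 | 1-[2,2-dimethyl-4-(phenylsulfonyl)cyclobutyl]pyrrolidine (racemic, formed in the flask) | CC1(C)CC(S(=O)(=O)c2ccccc2)C1N1CCCC1 | intermediate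
6 | 2,2-dimethyl-4-(phenylsulfonyl)butanal | CC(C)(C=O)CCS(=O)(=O)c1ccccc1 | intermediate
7 | (3R)-4,4-dimethyl-6-(phenylsulfonyl)hex-1-en-3-ol | C=C[C@@H](O)C(C)(C)CCS(=O)(=O)c1ccccc1 | intermediate
8 | methacrolein | CC(=C)C=O | starting material
9 | (3S)-2-methylhexa-1,5-dien-3-ol | C=C(C)[C@@H](O)CC=C | intermediate
10 | ethyl methacrylate | C=C(C)C(=O)OCC | starting material
11 | ethyl (2E,5S)-5-hydroxy-2,6-dimethylhepta-2,6-dienoate | C=C(C)[C@@H](O)C/C=C(\C)C(=O)OCC | intermediate
12 | (3R)-3-[chloro(diisopropyl)silyloxy]-4,4-dimethyl-6-(phenylsulfonyl)hex-1-ene (formed in the flask) | C=C[C@@H](O[Si](Cl)(C(C)C)C(C)C)C(C)(C)CCS(=O)(=O)c1ccccc1 | intermediate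
13 | ethyl (2E,5S)-5-{[(3R)-4,4-dimethyl-6-(phenylsulfonyl)hex-1-en-3-yl]oxy(diisopropyl)silyloxy}-2,6-dimethylhepta-2,6-dienoate | C=C[C@@H](O[Si](C(C)C)(C(C)C)O[C@H](C(C)=C)C/C=C(\C)C(=O)OCC)C(C)(C)CCS(=O)(=O)c1ccccc1 | intermediate
14 | ethyl (2E)-4-[(4S,7R)-2,2-diisopropyl-5-methyl-7-[2-methyl-4-(phenylsulfonyl)butan-2-yl]-4,7-dihydro-1,3,2-dioxasilepin-4-yl]-2-methylbut-2-enoate | CC(C)[Si]1(C(C)C)O[C@@H](C(C)(C)CCS(=O)(=O)c2ccccc2)C=C(C)[C@H](C/C=C(\C)C(=O)OCC)O1 | intermediate
15 | ethyl (2E,5S,6Z,8R)-5,8-dihydroxy-2,6,9,9-tetramethyl-11-(phenylsulfonyl)undeca-2,6-dienoate | O[C@@H](C(C)(C)CCS(=O)(=O)c1ccccc1)/C=C(C)\[C@H](C/C=C(\C)C(=O)OCC)O | intermediate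
16 | ethyl (2E,5S,6Z,8R)-5,8-bis(tert-butyldimethylsilyloxy)-2,6,9,9-tetramethyl-11-(phenylsulfonyl)undeca-2,6-dienoate | CC(C)(C)[Si](C)(C)O[C@@H](C(C)(C)CCS(=O)(=O)c1ccccc1)/C=C(C)\[C@H](C/C=C(\C)C(=O)OCC)O[Si](C)(C)C(C)(C)C | intermediate
17 | (2E,5S,6Z,8R)-5,8-bis(tert-butyldimethylsilyloxy)-2,6,9,9-tetramethyl-11-(phenylsulfonyl)undeca-2,6-dien-1-ol | CC(C)(C)[Si](C)(C)O[C@@H](C(C)(C)CCS(=O)(=O)c1ccccc1)/C=C(C)\[C@H](C/C=C(\C)CO)O[Si](C)(C)C(C)(C)C | intermediate
18 | (2E,5S,6Z,8R)-1-bromo-5,8-bis(tert-butyldimethylsilyloxy)-2,6,9,9-tetramethyl-11-(phenylsulfonyl)undeca-2,6-diene | CC(C)(C)[Si](C)(C)O[C@@H](C(C)(C)CCS(=O)(=O)c1ccccc1)/C=C(C)\[C@H](C/C=C(\C)CBr)O[Si](C)(C)C(C)(C)C | intermediate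
19 | (1S,3E,9R,10Z)-1,9-bis(tert-butyldimethylsilyloxy)-4,8,8,11-tetramethyl-6-(phenylsulfonyl)cycloundeca-3,10-diene (C6 epimers) | CC(C)(C)[Si](C)(C)O[C@H]1C/C=C(\C)CC(S(=O)(=O)c2ccccc2)CC(C)(C)[C@H](O[Si](C)(C)C(C)(C)C)/C=C\1C | intermediate
20 | (1S,3E,9R,10Z)-1,9-bis(tert-butyldimethylsilyloxy)-4,8,8,11-tetramethylcycloundeca-3,10-diene | CC(C)(C)[Si](C)(C)O[C@H]1C/C=C(\C)CCCC(C)(C)[C@H](O[Si](C)(C)C(C)(C)C)/C=C\1C | intermediate
21 | (1S,3E,9R,10Z)-4,8,8,11-tetramethylcycloundeca-3,10-diene-1,9-diol | O[C@H]1C/C=C(\C)CCCC(C)(C)[C@H](O)/C=C\1C | intermediate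
22 | vanillic acid | COc1cc(C(=O)O)ccc1O | starting material
23 | tert-butyldimethylsilyl 4-(tert-butyldimethylsilyloxy)-3-methoxybenzoate (formed in the flask) | COc1cc(C(=O)O[Si](C)(C)C(C)(C)C)ccc1O[Si](C)(C)C(C)(C)C | intermediate
24 | 4-(tert-butyldimethylsilyloxy)-3-methoxybenzoic acid | COc1cc(C(=O)O)ccc1O[Si](C)(C)C(C)(C)C | intermediate
25 | (1S,3E,9R,10Z)-9-hydroxy-4,8,8,11-tetramethylcycloundeca-3,10-dien-1-yl 4-(tert-butyldimethylsilyloxy)-3-methoxybenzoate | COc1cc(C(=O)O[C@H]2C/C=C(\C)CCCC(C)(C)[C@H](O)/C=C\2C)ccc1O[Si](C)(C)C(C)(C)C | intermediate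
26 | (1S,3E,9R,10Z)-9-acetoxy-4,8,8,11-tetramethylcycloundeca-3,10-dien-1-yl 4-(tert-butyldimethylsilyloxy)-3-methoxybenzoate | COc1cc(C(=O)O[C@H]2C/C=C(\C)CCCC(C)(C)[C@H](OC(C)=O)/C=C\2C)ccc1O[Si](C)(C)C(C)(C)C | intermediate
27 | (1S,3E,9R,10Z)-9-acetoxy-4,8,8,11-tetramethylcycloundeca-3,10-dien-1-yl 4-hydroxy-3-methoxybenzoate | COc1cc(C(=O)O[C@H]2C/C=C(\C)CCCC(C)(C)[C@H](OC(C)=O)/C=C\2C)ccc1O | target

**Step count and risks**

Total: 17 steps. Longest linear sequence: 14 steps (1, 2, 5–13, 15–17 from isobutyraldehyde; equally 3, 4, 5–13, 15–17 from methacrolein).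

Step 11, macrocyclisation. Intermolecular alkylation and base-induced elimination of the bromide may outrun the entropically slow closure of the eleven-membered ring by a hard lithium sulfonyl carbanion. The fallback sets out from 17 and comes back at 19; it replaces the SN2 closure by a Tsuji–Trost allylation with a softer, doubly stabilised nucleophile. Treating 17 with LiN(iPr)2 (3.2 equiv) and methyl chloroformate (2.1 equiv) at −78 °C should carbonate the alkoxide and carboxylate the sulfonyl carbanion in one operation, giving the allylic methyl carbonate with an α-methoxycarbonyl sulfone F1. Pd(PPh3)4 (zerovalent palladium, 10 mol%) in THF at 65 °C under slow addition ionises the carbonate; the methoxide released deprotonates the sulfonyl ester, and attack at the less hindered C5 terminus of the π-allyl complex should give the macrocyclic α-sulfonyl ester F2. Dealkoxycarbonylation of the Krapcho type (Me4NOAc, HMPA, 100 °C, conditions that spare the silyl ethers) then returns to 19.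

Step 6, ring-closing metathesis. Ring closure onto the hindered 1,1-disubstituted C11 alkene may be so slow, with the C10 vinyl group itself neopentylic, that catalyst decay and dimerisation through the vinyl groups take over. The fallback sets out from 7 and comes back at 15; it builds the cis C10=C11 bond inside a five-membered lactone without metathesis at C10 and sets C1 afterwards. Esterification of 7 with 2-(diethoxyphosphoryl)propanoic acid (DCC, DMAP) gives the phosphonopropionate ester F3, and ozonolysis (O3, CH2Cl2, −78 °C; Me2S) cuts the vinyl group to the α-acyloxy aldehyde F4. Intramolecular Horner–Wadsworth–Emmons olefination (LiCl, iPr2NEt, MeCN) closes the 3-methyl-5-substituted butenolide F5, whose ring fixes C9 and C1 cis across the alkene. iBu2AlH at −78 °C gives the lactol F6, used crude to avoid dehydration to a furan. Allylboration of its open hydroxy-enal form with B-allyldiisopinocampheylborane (the enantiomer that delivers C1 as S, by Si-face attack) gives the allylated Z-ene-1,4-diol F7. Cross-metathesis of F7 with 10 under the conditions of step 4 gives 15.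

Step 15, site-selective esterification. Acylation may lose site selectivity (both hydroxyls, or the C9 hydroxyl, being acylated), and DMAP may promote acyl migration between O1 and O9. The fallback sets out from 21 and comes back at 26; it replaces direct discrimination by a protect–acetylate–deprotect–acylate sequence that uses the larger steric demand of a silyl chloride. Et3SiCl/imidazole at −20 °C should silylate only the less hindered C1 hydroxyl to give the C1 triethylsilyl ether F8; Ac2O/DMAP gives the C9 acetate F9; HF·pyridine (buffered with pyridine, 0 °C) removes the silyl group to give the C1 alcohol C9 acetate F10. Esterification of F10 with 24 (EDC·HCl, DMAP), now without a competing hydroxyl, gives 26.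

**Further compounds**

F1 | step 11 | methyl (4E,7S,8Z,10R)-7,10-bis(tert-butyldimethylsilyloxy)-4,8,11,11-tetramethyl-3-methoxycarbonyloxy... described as: 17 with C5–OH converted to OCO2CH3 and C6 carrying CO2CH3 beside SO2Ph (C6 epimers) | CC(C)(C)[Si](C)(C)O[C@@H](C(C)(C)CC(C(=O)OC)S(=O)(=O)c1ccccc1)/C=C(C)\[C@H](C/C=C(\C)COC(=O)OC)O[Si](C)(C)C(C)(C)C
F2 | step 11 | methyl (3E,9R,10Z,1S)-1,9-bis(tert-butyldimethylsilyloxy)-4,8,8,11-tetramethyl-6-(phenylsulfonyl)cycloundeca-3,10-diene-6-carboxylate (ring numbering of the plan, C6 epimers) | CC(C)(C)[Si](C)(C)O[C@H]1C/C=C(\C)CC(C(=O)OC)(S(=O)(=O)c2ccccc2)CC(C)(C)[C@H](O[Si](C)(C)C(C)(C)C)/C=C\1C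
F3 | step 6 | (3R)-4,4-dimethyl-6-(phenylsulfonyl)hex-1-en-3-yl 2-(diethoxyphosphoryl)propanoate | C=C[C@@H](OC(=O)C(C)P(=O)(OCC)OCC)C(C)(C)CCS(=O)(=O)c1ccccc1
F4 | step 6 | 3,3-dimethyl-1-oxo-5-(phenylsulfonyl)pentan-2-yl 2-(diethoxyphosphoryl)propanoate (carbinol configuration as in 7) | O=C[C@@H](OC(=O)C(C)P(=O)(OCC)OCC)C(C)(C)CCS(=O)(=O)c1ccccc1
F5 | step 6 | (5R)-3-methyl-5-[2-methyl-4-(phenylsulfonyl)butan-2-yl]furan-2(5H)-one | CC1=C[C@H](C(C)(C)CCS(=O)(=O)c2ccccc2)OC1=O
F6 | step 6 | (5R)-3-methyl-5-[2-methyl-4-(phenylsulfonyl)butan-2-yl]-2,5-dihydrofuran-2-ol (anomers) | CC1=C[C@H](C(C)(C)CCS(=O)(=O)c2ccccc2)OC1O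
F7 | step 6 | (4S,5Z,7R)-5,8,8-trimethyl-10-(phenylsulfonyl)deca-1,5-diene-4,7-diol | C=CC[C@H](O)/C(C)=C\[C@@H](O)C(C)(C)CCS(=O)(=O)c1ccccc1
F8 | step 15 | (1R,2Z,4S,7E)-2,7,11,11-tetramethyl-4-(triethylsilyloxy)cycloundeca-2,7-dien-1-ol, i.e. 21 silylated at O1 (plan numbering: 1S,9R) | CC[Si](CC)(CC)O[C@H]1C/C=C(\C)CCCC(C)(C)[C@H](O)/C=C\1C
F9 | step 15 | 9-O-acetyl-1-O-triethylsilyl derivative of 21 (plan numbering: 1S,9R; 3E,10Z) | CC[Si](CC)(CC)O[C@H]1C/C=C(\C)CCCC(C)(C)[C@H](OC(C)=O)/C=C\1C
F10 | step 15 | 9-O-acetyl derivative of 21 with free C1 hydroxyl (plan numbering: 1S,9R; 3E,10Z) | O[C@H]1C/C=C(\C)CCCC(C)(C)[C@H](OC(C)=O)/C=C\1C
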